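**Same concentration.** What stayed the same across the earlier runs was the concentration dissolved, not the percentage: gamma ended at 5.9 % of its charge and zeta at 4.3 % of a larger one, which is 0.00295 M and 0.00322 M. From the mean of gamma's last two readings I took c* = 0.00298 M as the ceiling, the dissolved concentration standing over remaining solid (the solubility limit).

| flask | solid substrate | partner | remark | time |
|---|---|---|---|---|
| gamma | 0.050 M | 0.13 M | run made earlier |  |
| alpha | 0.050 M | 0.20 M | run made earlier |  |
| zeta | 0.075 M | 0.090 M | run made earlier |  |
| flask | 0.050 M | 0.0900 M |  | 10 h |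

| run | time / h | dissolved substrate / % | solid substrate / % |
|---|---|---|---|
| gamma | 0.500 | 1.7 | 97.9 |
| gamma | 0.833 | 2.2 | 95.8 |
| gamma | 1.33 | 4.1 | 94.7 |
| gamma | 2.00 | 4.4 | 93.8 |
| gamma | 4.00 | 6.0 | 93.2 |
| gamma | 6.00 | 5.9 | 92.4 |
| alpha | 1.00 | 3.6 | 95.3 |
| alpha | 2.00 | 4.0 | 93.9 |
| alpha | 3.00 | 3.9 | 92.7 |
| alpha | 4.00 | 5.6 | 92.2 |
| alpha | 5.00 | 5.6 | 92.6 |
| alpha | 6.00 | 5.2 | 92.6 |
| zeta | 0.500 | 1.4 | 98.7 |
| zeta | 0.833 | 1.3 | 98.0 |
| zeta | 1.50 | 4.2 | 96.1 |
| zeta | 3.00 | 3.2 | 95.7 |
| zeta | 6.00 | 4.3 | 95.4 |

(scatter of a reading: 0.5 percentage points)

- a species is counted by the solid substrate in it: one side product counts as two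
- amounts and yields of target count idle adduct too
- given per volume of solution although it is solid: solid substrate
- the numbers in the tables scatter with a standard deviation of 0.5 percentage points
- steps under discussion: partner + target <-> idle adduct; partner -> decomposed reagent; dissolved substrate + partner -> target; dissolved substrate + target -> side product; 2 partner -> homo dimer; solid substrate <-> dissolved substrate
- at the start none of the solid substrate is in solution
- dissolved substrate means what is dissolved; the solid is not counted in it

* concentration of dissolved substrate at 10 h, in M
* concentration of solid substrate at 10 h, in M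

**The opposite.** To end well below c*, the flask would need too short a time, a charge too small to reach c*, or a lasting drain of like size to the dissolving. Its time is longer than the 4.00 h by which gamma stood at its level, and its charge is 16.8 times c*. Gamma, with the same charge and more partner, had lost 1.70 % of its charge to reaction by 6.00 h. Its solid had dissolved faster over the first 0.500 h than that average drain, by a factor of 14.8. So I reckoned c* for the dissolved substrate and gamma's last solid reading, 0.0462 M, for the solid.

**The forecast.** It gave 0.0029 M (0.0025 M to 0.0032 M) and 0.0464 M (0.0452 M to 0.0472 M), holding that “the flask should still be saturated at 10 h”. My ceiling lay slightly above its first number, and my solid slightly below its second.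

**The result.** The flask gave 0.00286 M dissolved and 0.0461 M solid.

    partner + target ⇌ idle adduct, settled at all times (K = 330 M⁻¹)
    partner → decomposed reagent (k = 2.20 × 10⁻⁴ s⁻¹)
    dissolved substrate + partner → target (k = 0.00140 M⁻¹ s⁻¹)
    dissolved substrate + target → side product (k = 0.0110 M⁻¹ s⁻¹)
    2 partner → homo dimer (k = 4.50 × 10⁻⁴ M⁻¹ s⁻¹)
    solid substrate ⇌ dissolved substrate, rate k6*(cs6 - [dissolved substrate]) while solid is left; crystals form when [dissolved substrate] > cs6 (solubility = 2.90 mM, k = 2.90 × 10⁻⁴ s⁻¹)

The low solubility of dissolved substrate accounts for a large part of this: the same flask without that limit stands at 0.0191 M, not 0.00286 M. A neighbour flask with 0.020 M of solid substrate still has a charge of 6.71 times c*, so I set its dissolved substrate at 0.00298 M and its solid just under 0.0170 M. It holds 0.00286 M dissolved and 0.0161 M solid.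

The readings are simulated for substances that don't exist.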